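**Retrosynthetic overview**
1. Target 15 (meso hexaphenol) comes from hexabenzyl ether 14 by one neutral global hydrogenolysis.
2. 14 is cut at both aryl–C(O) and both C(O)–Cα bonds: a palladium-catalysed oxidative syn-diaroylation joins one Z-alkene 12, two CO and two molecules of arylboronic acid 6. Z geometry plus syn addition gives the meso relationship.
3. Fragment 1 (boronic acid 6) comes from resorcinol by benzylation, bromination and borylation.
4. Fragment 2 (Z-alkene 12) comes from 4-bromophenol and allyl bromide by benzylation, Grignard allylation and Z-selective homometathesis.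
5. No ring is formed in the route; all four benzene rings are carried in intact from resorcinol (two) and 4-bromophenol (two).

Assumption: the two descriptors in the SMILES work out as (2S,3R) on a constitutionally symmetric backbone, which is the meso, achiral diastereomer, so the route controls relative configuration only.

**Step 1**
Reactants: 1 resorcinol
Product: 2 1,3-bis(benzyloxy)benzene
Conditions: BnBr (2.2 equiv), K2CO3 (3 equiv), DMF, 60 °C
Reagents that add atoms: benzyl bromide, BrCc1ccccc1
Why: Williamson ether synthesis; phenoxide O-alkylation in a dipolar aprotic solvent is clean and installs protecting groups that come off later by neutral hydrogenolysis.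

**Step 2**
Reactants: 2 1,3-bis(benzyloxy)benzene
Product: 3 1-bromo-2,4-bis(benzyloxy)benzene
Conditions: NBS (1.0 equiv), MeCN, 0 → 20 °C
Reagents that add atoms: N-bromosuccinimide, O=C1CCC(=O)N1Br
Why: Electrophilic aromatic bromination; C4 is para to one alkoxy group and ortho to the other, while the hindered C2 between the two ethers is not attacked.

**Step 3**
Reactants: 3 1-bromo-2,4-bis(benzyloxy)benzene
Product: 6 [2,4-bis(benzyloxy)phenyl]boronic acid, via aryllithium 4 (not isolated), via lithium aryltriisopropoxyborate 5 (not isolated)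
Conditions: n-BuLi (1.05 equiv), THF, −78 °C; B(OiPr)3 (1.5 equiv), −78 → 0 °C; 1 M HCl
Reagents that add atoms: triisopropyl borate, CC(C)OB(OC(C)C)OC(C)C; water, O
Why: Bromine–lithium exchange at −78 °C is faster than benzylic deprotonation of the ethers, and borate trapping followed by hydrolysis gives the boronic acid (lithiation–borylation).

**Step 4**
Reactants: 7 4-bromophenol
Product: 8 1-(benzyloxy)-4-bromobenzene
Conditions: BnBr (1.1 equiv), K2CO3 (2 equiv), acetone, reflux
Reagents that add atoms: benzyl bromide, BrCc1ccccc1
Why: Williamson ether synthesis on a simple phenol.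

**Step 5**
Reactants: 8 1-(benzyloxy)-4-bromobenzene; 9 allyl bromide
Product: 11 1-allyl-4-(benzyloxy)benzene, via arylmagnesium bromide 10 (not isolated)
Conditions: Mg, THF, 50 °C; then 9 (1.2 equiv), 0 → 20 °C
Reagents that add atoms: none
Why: Grignard formation followed by allylation of the aryl Grignard; the SN2 and SN2' pathways give the same allylarene.

**Step 6**
Reactants: 11 1-allyl-4-(benzyloxy)benzene (2 equiv)
Product: 12 (Z)-1,4-bis[4-(benzyloxy)phenyl]but-2-ene
Conditions: Ru(NO3)(=CH-C6H4-2-OiPr)(C22H29N2) (2 mol %; Z-selective cyclometalated Grubbs catalyst, C22H29N2 = 1-(adamantan-1-yl)-3-mesitylimidazolidin-2-ylidene metalated at adamantyl C2), THF, 35 °C, Ar sweep to remove C2H4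
Reagents that add atoms: none
Why: Z-selective olefin homometathesis; the chelating adamantyl–NHC forces side-bound metallacyclobutanes with both substituents syn, so allylarenes dimerise to the Z-alkene (Z:E checked by NMR, product recrystallised).

**Step 7**
Reactants: 12 (Z)-1,4-bis[4-(benzyloxy)phenyl]but-2-ene; 6 [2,4-bis(benzyloxy)phenyl]boronic acid; 13 carbon monoxide
Product: 14 (2R,3S)-1,4-bis[2,4-bis(benzyloxy)phenyl]-2,3-bis[4-(benzyloxy)benzyl]butane-1,4-dione (meso)
Conditions: Pd(OCOCF3)2 (10 mol %), N,N'-bis(2,6-dimethylphenyl)butane-2,3-diimine (11 mol %), p-benzoquinone (1.5 equiv), CO (5 bar), THF/H2O 20:1, 20 °C, 3 equiv of 6 in all added by syringe pump over 10 h (two molecules of 6 and two of CO are built into each molecule of 14); aqueous work-up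
Reagents that add atoms: second equivalent of boronic acid 6, OB(O)c1ccc(OCc2ccccc2)cc1OCc1ccccc1; second equivalent of carbon monoxide 13, [C-]#[O+]
Why: Proposed new method: a palladium-catalysed oxidative four-component syn-1,2-diaroylation of an unactivated internal alkene, in which ArB(OH)2 transmetalates to the cationic divalent palladium diimine complex, CO inserts to give an aroyl–palladium species, the Z-alkene inserts syn into the Pd–acyl bond to give a five-membered C,O-chelated β-ketoalkyl palladium (chelation and CO pressure suppress β-hydride elimination), a second CO inserts with retention at carbon, and a second ArB(OH)2 transmetalates before C(acyl)–C(aryl) reductive elimination releases the 1,4-diketone while benzoquinone returns zerovalent palladium to the divalent state, so that the net equation is 12 + 2 ArB(OH)2 + 2 CO + benzoquinone + 2 H2O → 14 + 2 B(OH)3 + hydroquinone; both aroyl groups therefore add to the same face of the Z-alkene, which sets the (2R,3S) meso configuration, and the closest known reaction types are the syn-stereospecific palladium-catalysed bis-alkoxycarbonylation of 1,2-disubstituted alkenes with CO, alcohol and benzoquinone, the acyl/alkene/CO insertion sequence of CO–olefin copolymerisation, and the oxidative carbonylative coupling of arylboronic acids.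

**Step 8**
Reactants: 14 (2R,3S)-1,4-bis[2,4-bis(benzyloxy)phenyl]-2,3-bis[4-(benzyloxy)benzyl]butane-1,4-dione
Product: 15 (2R,3S)-1,4-bis(2,4-dihydroxyphenyl)-2,3-bis(4-hydroxybenzyl)butane-1,4-dione (meso; target CNP0406969.1)
Conditions: H2 (1 atm), Pd/C (10 wt % Pd), THF/MeOH 1:1, 20 °C
Reagents that add atoms: none
Why: Catalytic hydrogenolysis of the six benzyl ethers under neutral conditions, so the epimerisable α-stereocentres and the 1,4-diketone (furan formation) see neither acid nor base, and the electron-rich ortho-oxygenated aryl ketones resist reduction.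

**Compound list**
1 | resorcinol | Oc1cccc(O)c1 | starting material
2 | 1,3-bis(benzyloxy)benzene | c1ccccc1COc1cccc(OCc2ccccc2)c1 | intermediate
3 | 1-bromo-2,4-bis(benzyloxy)benzene | Brc1ccc(OCc2ccccc2)cc1OCc1ccccc1 | intermediate
4 | [2,4-bis(benzyloxy)phenyl]lithium (not isolated) | [Li]c1ccc(OCc2ccccc2)cc1OCc1ccccc1 | intermediate
5 | lithium [2,4-bis(benzyloxy)phenyl]triisopropoxyborate (not isolated) | [Li+].CC(C)O[B-](OC(C)C)(OC(C)C)c1ccc(OCc2ccccc2)cc1OCc1ccccc1 | intermediate
6 | [2,4-bis(benzyloxy)phenyl]boronic acid | OB(O)c1ccc(OCc2ccccc2)cc1OCc1ccccc1 | intermediate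
7 | 4-bromophenol | Oc1ccc(Br)cc1 | starting material
8 | 1-(benzyloxy)-4-bromobenzene | Brc1ccc(OCc2ccccc2)cc1 | intermediate
9 | allyl bromide | C=CCBr | starting material
10 | [4-(benzyloxy)phenyl]magnesium bromide (not isolated) | Br[Mg]c1ccc(OCc2ccccc2)cc1 | intermediate
11 | 1-allyl-4-(benzyloxy)benzene | C=CCc1ccc(OCc2ccccc2)cc1 | intermediate
12 | (Z)-1,4-bis[4-(benzyloxy)phenyl]but-2-ene | c1ccccc1COc1ccc(C/C=C\Cc2ccc(OCc3ccccc3)cc2)cc1 | intermediate
13 | carbon monoxide | [C-]#[O+] | starting material
14 | (2R,3S)-1,4-bis[2,4-bis(benzyloxy)phenyl]-2,3-bis[4-(benzyloxy)benzyl]butane-1,4-dione (meso) | O=C(c1ccc(OCc2ccccc2)cc1OCc1ccccc1)[C@@H](Cc1ccc(OCc2ccccc2)cc1)[C@@H](Cc1ccc(OCc2ccccc2)cc1)C(=O)c1ccc(OCc2ccccc2)cc1OCc1ccccc1 | intermediate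
15 | (2R,3S)-1,4-bis(2,4-dihydroxyphenyl)-2,3-bis(4-hydroxybenzyl)butane-1,4-dione (meso) | O=C(c1ccc(O)cc1O)[C@@H](Cc1ccc(O)cc1)[C@@H](Cc1ccc(O)cc1)C(=O)c1ccc(O)cc1O | target

**Total step count:** 8 (steps 1–3 for fragment 1, steps 4–6 for fragment 2, steps 7–8 after convergence).
**Longest linear sequence:** 5 steps (1, 2, 3, 7, 8 or 4, 5, 6, 7, 8).

**Steps most likely to fail**

Step 7 (the new syn-diaroylation). The aroyl–palladium species may be intercepted by a second boronic acid before the internal alkene inserts, giving the diaryl ketone. Insertion of a 1,2-disubstituted alkene may also be slow, and β-hydride elimination or double-bond migration would erode the meso outcome. Any (E)-12 carried in would give the racemic diastereomer of 14, to be removed by crystallisation. The fallback uses known chemistry, sets out from 12 and comes back at 14. First, 12 undergoes the established syn-stereospecific bis(methoxycarbonylation) [Pd(OCOCF3)2, the same diimine, p-TsOH (cat.), p-benzoquinone, CO (4 bar), MeOH/THF, 20 °C] to give dimethyl meso-2,3-bis[4-(benzyloxy)benzyl]succinate F1. Next, F1 is converted without base by dimethylaluminium benzenethiolate F2 (made in the flask from Me3Al and PhSH, CH2Cl2, 0 → 20 °C) into S,S'-diphenyl meso-2,3-bis[4-(benzyloxy)benzyl]butanebis(thioate) F3. Finally, F3 undergoes a double Liebeskind–Srogl acyl coupling with two equivalents of boronic acid 6 [Pd2(dba)3 as zerovalent palladium source, tri(2-furyl)phosphine, copper thiophene-2-carboxylate Cu(O2CC4H3S), THF, 50 °C] to give 14. The conditions are neutral, so the meso centres set in the carbonylation are kept.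

Step 6 (Z-selective homometathesis). Secondary metathesis can erode the Z:E ratio, and ruthenium hydrides can move the double bond into conjugation with the arene. The fallback replaces metathesis by alkyne semi-hydrogenation, sets out from 8 and comes back at 12. First, 8 is converted through Grignard 10 (Mg, THF) and paraformaldehyde into [4-(benzyloxy)phenyl]methanol F4. PBr3 (Et2O, 0 °C) then gives 1-(benzyloxy)-4-(bromomethyl)benzene F5. Two equivalents of F5 are coupled with ethyne-1,2-diylbis(magnesium bromide) F6 (from acetylene and EtMgBr in THF) under CuCl catalysis (5 mol %) to give 1,4-bis[4-(benzyloxy)phenyl]but-2-yne F7. Syn semi-hydrogenation [H2 (1 atm), Pd/CaCO3 poisoned with Pb(OAc)2, quinoline, EtOAc] delivers 12 with the Z geometry fixed by the mechanism.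

Step 8 (global hydrogenolysis). Six benzyl ethers must be cleaved without reducing the two aryl ketones, and the polar hexaphenol may adsorb on the catalyst. The fallback is non-reductive, sets out from 14 and comes back at 15. It treats 14 with BCl3 and pentamethylbenzene as benzyl-cation scavenger in CH2Cl2 at −78 °C and quenches cold with MeOH, which cleaves the aryl benzyl ethers by Lewis-acid dealkylation at a temperature too low for enolisation or furan formation. It makes no new compound (entry F0).

**Further compounds**
F1 | step 7 | dimethyl meso-(2R,3S)-2,3-bis[4-(benzyloxy)benzyl]succinate | COC(=O)[C@@H](Cc1ccc(OCc2ccccc2)cc1)[C@@H](Cc1ccc(OCc2ccccc2)cc1)C(=O)OC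
F2 | step 7 | dimethylaluminium benzenethiolate | C[Al](C)Sc1ccccc1
F3 | step 7 | S,S'-diphenyl meso-(2R,3S)-2,3-bis[4-(benzyloxy)benzyl]butanebis(thioate) | O=C(Sc1ccccc1)[C@@H](Cc1ccc(OCc2ccccc2)cc1)[C@@H](Cc1ccc(OCc2ccccc2)cc1)C(=O)Sc1ccccc1
F4 | step 6 | [4-(benzyloxy)phenyl]methanol | OCc1ccc(OCc2ccccc2)cc1
F5 | step 6 | 1-(benzyloxy)-4-(bromomethyl)benzene | BrCc1ccc(OCc2ccccc2)cc1
F6 | step 6 | ethyne-1,2-diylbis(magnesium bromide) | Br[Mg]C#C[Mg]Br
F7 | step 6 | 1,4-bis[4-(benzyloxy)phenyl]but-2-yne | c1ccccc1COc1ccc(CC#CCc2ccc(OCc3ccccc3)cc2)cc1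
F0 | step 8 | none | none
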